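**Retrosynthetic overview**
1. Target ⇐ late acylation and hydroxyl-directed epoxidation of a 6/10/5 core; the γ-lactone (C8–C17 bond, C8 and C17 stereocentres) comes from an intramolecular SmI2 Reformatsky reaction onto a C8 ketone.
2. Key step: Grob (Wharton) fragmentation of the C3–C8 bond of a linear 6-6-6 tricycle, which opens the ten-membered ring and sets the (Z)-C3=C4 alkene and the C8 ketone at once.
3. Tricycle ⇐ two Diels–Alder reactions on one quinone (ring B): first ring A (C1, C10, C11, C14), then ring C (C3, C4, C7, C8); C2 and C9 are set by hydroxyl-directed reductions on the rigid tricycle.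
4. Ring order: ring B (quinone) → ring A → ring C → ten-membered ring (by cleaving the ring B/ring C fusion bond) → lactone → epoxide.

Assumption: briarane numbering (C1–C20) is used for every intermediate, β means the face of the C15 methyl; the antipode of the step 7 catalyst is taken if its facial sense proves opposite to the one drawn.

**Route**

Step 1
Reactants: 1 glutaconaldehyde potassium salt
Product: 2 (2E,4E)-5-(triethylsilyloxy)penta-2,4-dienal
Conditions: TESCl, THF/DMF, 0 °C to rt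
Reagents that add atoms: chlorotriethylsilane CC[Si](CC)(CC)Cl
Why: O-silylation of the delocalised dienolate keeps the all-trans geometry of the salt.

Step 2
Reactants: 2 (2E,4E)-5-(triethylsilyloxy)penta-2,4-dienal
Product: 3 (2E,4E)-5-(triethylsilyloxy)penta-2,4-dien-1-ol
Conditions: NaBH4, EtOH/THF, −20 °C
Reagents that add atoms: none
Why: 1,2-hydride reduction of the aldehyde; the silyl dienol ether is untouched at low temperature.

Step 3
Reactants: 3 (2E,4E)-5-(triethylsilyloxy)penta-2,4-dien-1-ol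
Product: 4 diene A, triethyl{[(1E,3E)-5-(phenylsulfanyl)penta-1,3-dien-1-yl]oxy}silane
Conditions: PhSSPh, PBu3, pyridine, 0 °C to rt
Reagents that add atoms: diphenyl disulfide c1ccc(SSc2ccccc2)cc1
Why: Hata reaction, in which the oxyphosphonium ion is displaced by thiolate (SN2) at the primary carbon; no stereocentre is involved.

Step 4
Reactants: 5 2-hydroxy-5-methyl-1,4-benzoquinone
Product: 6 2-[(4-methoxybenzyl)oxy]-5-methyl-1,4-benzoquinone
Conditions: PMBCl, Ag2O, CH2Cl2, rt, dark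
Reagents that add atoms: 4-methoxybenzyl chloride COc1ccc(CCl)cc1
Why: Williamson-type O-alkylation of the vinylogous acid via its silver salt; the resulting vinylogous ester deactivates its own double bond for step 7.

Step 5
Reactants: 7 1,3-diacetoxyacetone; 8 (triphenylphosphoranylidene)acetaldehyde
Product: 9 4-acetoxy-3-(acetoxymethyl)but-2-enal
Conditions: toluene, 80 °C
Reagents that add atoms: none
Why: Wittig olefination of an activated ketone with a stabilised ylide; the two CH2OAc arms are identical, so no alkene geometry arises.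

Step 6
Reactants: 9 4-acetoxy-3-(acetoxymethyl)but-2-enal
Product: 10 diene C, (1Z,3E)-2-(acetoxymethyl)-4-(trimethylsilyloxy)buta-1,3-dien-1-yl acetate
Conditions: TMSOTf, Et3N, Et2O, −78 to 0 °C
Reagents that add atoms: trimethylsilyl triflate C[Si](C)(C)OS(=O)(=O)C(F)(F)F
Why: silyl dienol ether formation by γ-deprotonation of the O-silylated enal (both γ positions are equivalent); only the isomer with both oxygens outside reaches the s-cis form needed in step 10.

Step 7
Reactants: 4 diene A; 6 2-[(4-methoxybenzyl)oxy]-5-methyl-1,4-benzoquinone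
Product: 13 trans-fused ring A/B hydroxy enedione, via cis-fused TES adduct 11 (not isolated), via trans-fused TES ether 12 (not isolated)
Conditions: (R)-B-o-tolyl-diphenylprolinol oxazaborolidine·HNTf2 (20 mol %), CH2Cl2, −78 °C; then DBU (cat.), 0 °C; then 1 M HCl, THF, 0 °C
Reagents that add atoms: none
Why: catalytic enantioselective quinone Diels–Alder reaction in which the Lewis acid binds the vinylogous-ester carbonyl (C2=O), so the methyl-bearing C1=C10 bond reacts with the nucleophilic diene terminus C11 at C10; endo addition sets C1, C14 and C11 (OTES and CH2SPh cis to the carbonyl carbons, trans to the methyl), DBU then epimerises C10 to the thermodynamic trans fusion, and acid cleaves the TES ether.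

Step 8
Reactants: 13 trans-fused ring A/B hydroxy enedione
Product: 15 12α,13α,14α-triol, via osmate ester 14 (not isolated)
Conditions: OsO4 (1.05 equiv), TMEDA, CH2Cl2, −78 °C; then aq. Na2SO3, THF, rt
Reagents that add atoms: osmium tetroxide O=[Os](=O)(=O)=O
Why: Donohoe hydrogen-bond-directed dihydroxylation, in which OsO4·TMEDA is delivered syn to the free C14 hydroxyl and anti to the axial C15 methyl, giving the all-cis triol; the electron-poor alkoxy enedione alkene and the sulfide are left alone at −78 °C.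

Step 9
Reactants: 15 12α,13α,14α-triol
Product: 16 12,13-acetonide with free 14α-OH
Conditions: 2,2-dimethoxypropane, PPTS (cat.), CH2Cl2, 0 °C
Reagents that add atoms: 2,2-dimethoxypropane COC(C)(C)OC
Why: acetonide formation (transketalisation) on the less hindered cis-12,13-diol; the C14 hydroxyl is neopentyl and hydrogen-bonded to the C2 carbonyl, so it stays free.

Step 10
Reactants: 16 12,13-acetonide with free 14α-OH; 10 diene C
Product: 18 tricyclic 2,9-diketone with free 7α-OH, via C7 TMS ether adduct 17 (not isolated)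
Conditions: toluene, BHT, 90 °C; then AcOH/THF/H2O, 0 °C
Reagents that add atoms: none
Why: second Diels–Alder reaction, in which the nucleophilic terminus C4 of the 1-silyloxy diene bonds to C3 (β to the C9 carbonyl, which is not conjugated to the ether donor) and the diene adds endo to the α face opposite the axial C15 methyl, setting 3β-H, 8β-O, 4α-OAc and 7α-O; work-up cleaves the TMS ether.

Step 11
Reactants: 18 tricyclic 2,9-diketone with free 7α-OH
Product: 19 2β,7α,9β,14α-tetraol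
Conditions: Me4NBH(OAc)3, MeCN/AcOH (1:1), −30 to 0 °C
Reagents that add atoms: none
Why: double Evans–Saksena directed reduction, in which each β-hydroxy ketone receives hydride intramolecularly from its α-face hydroxyl (O14 to C2, O7 to C9), giving the 2β and 9β alcohols (1,3-anti) on faces that external hydride cannot reach.

Step 12
Reactants: 19 2β,7α,9β,14α-tetraol
Product: 20 2,7,14-tris(triethylsilyl) ether with free 9β-OH
Conditions: TESOTf (3.3 equiv), 2,6-lutidine, CH2Cl2, −78 °C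
Reagents that add atoms: triethylsilyl triflate CC[Si](CC)(CC)OS(=O)(=O)C(F)(F)F
Why: silylation under kinetic control; the axial C9 hydroxyl, flanked by two fully substituted carbons and 1,3-diaxial to the C15 methyl, is the slowest and stays free at −78 °C.

Step 13
Reactants: 20 2,7,14-tris(triethylsilyl) ether with free 9β-OH
Product: 21 9-O-TBS-2,7,14-tri-O-TES ether
Conditions: TBSOTf, 2,6-lutidine, CH2Cl2, 0 to 40 °C
Reagents that add atoms: tert-butyldimethylsilyl triflate CC(C)(C)[Si](C)(C)OS(=O)(=O)C(F)(F)F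
Why: forcing silylation of the last hindered secondary alcohol; the different silyl group lets C7 be freed alone in step 19.

Step 14
Reactants: 21 9-O-TBS-2,7,14-tri-O-TES ether
Product: 23 11(20)-exocyclic alkene, via sulfoxide 22 (not isolated)
Conditions: mCPBA (1.0 equiv), CH2Cl2, −78 °C; then NaHCO3, toluene, 100 °C
Reagents that add atoms: none
Why: sulfide oxidation followed by thermal syn-elimination of the sulfoxide; C11–H is the only β hydrogen, so only the exocyclic C11=C20 alkene can form.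

Step 15
Reactants: 23 11(20)-exocyclic alkene
Product: 24 tertiary C8 alcohol
Conditions: DDQ, CH2Cl2/pH 7 buffer (10:1), 0 °C
Reagents that add atoms: none
Why: oxidative PMB ether cleavage (hydride abstraction, then hydrolysis of the oxocarbenium ion) frees the tertiary alcohol without touching silyl ethers, acetates or alkenes.

Step 16
Reactants: 24 tertiary C8 alcohol
Product: 25 4α,8β,16-triol
Conditions: K2CO3 (cat.), MeOH, 0 °C
Reagents that add atoms: none
Why: Zemplén-type transesterification removes the two allylic acetates; silyl ethers and the acetonide are inert.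

Step 17
Reactants: 25 4α,8β,16-triol
Product: 26 16-acetate with free 4α-OH and 8β-OH
Conditions: AcCl (1.05 equiv), 2,4,6-collidine, CH2Cl2, −78 °C
Reagents that add atoms: acetyl chloride CC(Cl)=O
Why: selective acylation of the primary allylic alcohol over the secondary and tertiary ones.

Step 18
Reactants: 26 16-acetate with free 4α-OH and 8β-OH
Product: 28 ten-membered ring C8 ketone, via C4 mesylate 27 (not isolated)
Conditions: Ms2O, Et3N, CH2Cl2, −40 °C; then KN(SiMe3)2, THF, −78 to 0 °C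
Reagents that add atoms: none
Why: Grob (Wharton) fragmentation, in which the trans ring A/B fusion locks the pseudo-equatorial C4 mesylate antiperiplanar to the C3–C8 bond with C2 axial on ring C, so the C8 alkoxide expels mesylate to give the C8 ketone and the ring-cis (Z) C3=C4 alkene; the mesylate is not aligned with the C5=C6 π system, so allylic ionisation does not compete.

Step 19
Reactants: 28 ten-membered ring C8 ketone
Product: 29 7-hydroxy-8-ketone
Conditions: HF·pyridine, pyridine, THF, −20 °C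
Reagents that add atoms: none
Why: selective desilylation; the C7 TES ether is the only silyl ether flanked by two sp2 carbons (allylic, α to the ketone), so it is cleaved before the neopentyl-type C2 and C14 TES ethers and the C9 TBS ether.

Step 20
Reactants: 29 7-hydroxy-8-ketone; 30 2-bromopropanoyl bromide
Product: 31 7-O-(2-bromopropanoyl) ester
Conditions: pyridine, CH2Cl2, −40 °C
Reagents that add atoms: none
Why: O-acylation by the acid bromide; both CHBr epimers are carried on, since that carbon becomes an enolate.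

Step 21
Reactants: 31 7-O-(2-bromopropanoyl) ester
Product: 32 8α-hydroxy-7,8-γ-lactone
Conditions: SmI2 (2.2 equiv), THF, −78 °C
Reagents that add atoms: none
Why: intramolecular samarium Reformatsky reaction, in which the tethered enolate closes the trans-fused lactone because that path keeps C6 and C9 anticlinal across C7–C8 (the cis-fused path needs them eclipsed), giving 8α-OH; C17 settles with its methyl cis to the hydroxyl and trans to C9, the thermodynamic epimer reachable by enolisation.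

Step 22
Reactants: 32 8α-hydroxy-7,8-γ-lactone
Product: 33 2,9,14-triol
Conditions: HF·pyridine, THF, 0 to 40 °C
Reagents that add atoms: none
Why: fluoride-mediated cleavage of the remaining silyl ethers; the acetonide, acetate and lactone survive buffered HF.

Step 23
Reactants: 33 2,9,14-triol
Product: 34 2,9,14,16-tetraacetate 12,13-acetonide
Conditions: Ac2O, DMAP (cat.), pyridine, 0 °C to rt
Reagents that add atoms: acetic anhydride CC(=O)OC(C)=O
Why: DMAP-catalysed acetylation of the three secondary alcohols; the tertiary C8 hydroxyl is inert under these conditions.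

Step 24
Reactants: 34 2,9,14,16-tetraacetate 12,13-acetonide
Product: 35 12α,13α-diol
Conditions: 80% aq. AcOH, 40 °C
Reagents that add atoms: none
Why: mild acid hydrolysis of the acetonide; the acetates and the lactone are stable to aqueous acetic acid.

Step 25
Reactants: 35 12α,13α-diol
Product: 36 11α,20-epoxy-12α,13α-diol
Conditions: VO(acac)2 (5 mol %), tBuOOH, CH2Cl2, 0 °C
Reagents that add atoms: tert-butyl hydroperoxide CC(C)(C)OO
Why: hydroxyl-directed vanadium epoxidation (Sharpless type), in which the axial allylic C12 hydroxyl delivers oxygen to the α face of C11=C20; the ring diene has no free allylic alcohol and the homoallylic C8 hydroxyl directs far more slowly.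

Step 26
Reactants: 36 11α,20-epoxy-12α,13α-diol
Product: 37 CNP0303383.2
Conditions: (iPrCH2CO)2O, DMAP, Et3N, CH2Cl2, rt
Reagents that add atoms: 3-methylbutanoic anhydride CC(C)CC(=O)OC(=O)CC(C)C
Why: DMAP-catalysed (Steglich-type) acylation of the two secondary alcohols; the tertiary C8 hydroxyl and the epoxide survive.

**Compound list**

1 | glutaconaldehyde potassium salt | [K+].[O-]/C=C/C=C/C=O | starting material
2 | (2E,4E)-5-(triethylsilyloxy)penta-2,4-dienal | O=C/C=C/C=C/O[Si](CC)(CC)CC | intermediate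
3 | (2E,4E)-5-(triethylsilyloxy)penta-2,4-dien-1-ol | OC/C=C/C=C/O[Si](CC)(CC)CC | intermediate
4 | diene A, triethyl{[(1E,3E)-5-(phenylsulfanyl)penta-1,3-dien-1-yl]oxy}silane | CC[Si](CC)(CC)O/C=C/C=C/CSc1ccccc1 | intermediate
5 | 2-hydroxy-5-methyl-1,4-benzoquinone | CC1=CC(=O)C(O)=CC1=O | starting material
6 | 2-[(4-methoxybenzyl)oxy]-5-methyl-1,4-benzoquinone | CC1=CC(=O)C(OCc2ccc(OC)cc2)=CC1=O | intermediate
7 | 1,3-diacetoxyacetone | CC(=O)OCC(=O)COC(C)=O | starting material
8 | (triphenylphosphoranylidene)acetaldehyde | O=CC=P(c1ccccc1)(c1ccccc1)c1ccccc1 | starting material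
9 | 4-acetoxy-3-(acetoxymethyl)but-2-enal | CC(=O)OCC(COC(C)=O)=CC=O | intermediate
10 | diene C, (1Z,3E)-2-(acetoxymethyl)-4-(trimethylsilyloxy)buta-1,3-dien-1-yl acetate | C[Si](C)(C)O/C=C/C(COC(C)=O)=C/OC(C)=O | intermediate
11 | cis-fused ring A/B Diels–Alder adduct: 1β-Me, 10β-H, 14α-OTES, 11α-CH2SPh, 8-OPMB enedione | C[C@]12[C@@H](O[Si](CC)(CC)CC)C=C[C@@H](CSc3ccccc3)[C@H]1C(=O)C(OCc3ccc(OC)cc3)=CC2=O | intermediate
12 | trans-fused C10 epimer of 11 (10α-H), 14α-OTES | C[C@]12[C@@H](O[Si](CC)(CC)CC)C=C[C@@H](CSc3ccccc3)[C@@H]1C(=O)C(OCc3ccc(OC)cc3)=CC2=O | intermediate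
13 | trans-fused ring A/B hydroxy enedione: 1β-Me, 10α-H, 14α-OH, 11α-CH2SPh, 8-OPMB | C[C@]12[C@@H](O)C=C[C@@H](CSc3ccccc3)[C@@H]1C(=O)C(OCc3ccc(OC)cc3)=CC2=O | intermediate
14 | 12α,13α-osmate ester of 13 (OsO2·TMEDA glycolate) | C[C@]12[C@@H](O)[C@@H](O[Os-2]34(=O)(=O)[N+](C)(C)CC[N+]3(C)C)[C@@H](O4)[C@@H](CSc3ccccc3)[C@@H]1C(=O)C(OCc3ccc(OC)cc3)=CC2=O | intermediate
15 | 12α,13α,14α-triol | C[C@]12[C@@H](O)[C@@H](O)[C@@H](O)[C@@H](CSc3ccccc3)[C@@H]1C(=O)C(OCc3ccc(OC)cc3)=CC2=O | intermediate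
16 | 12,13-acetonide with free 14α-OH | C[C@]12[C@@H](O)[C@H]3OC(C)(C)O[C@H]3[C@@H](CSc3ccccc3)[C@@H]1C(=O)C(OCc3ccc(OC)cc3)=CC2=O | intermediate
17 | tricyclic Diels–Alder adduct, 7α-OTMS (3β-H, 4α-OAc, 8β-OPMB, 16-OAc) | C[C@]12[C@@H](O)[C@H]3OC(C)(C)O[C@H]3[C@@H](CSc3ccccc3)[C@@H]1C(=O)[C@@]4(OCc3ccc(OC)cc3)[C@@H](O[Si](C)(C)C)C=C(COC(C)=O)[C@@H](OC(C)=O)[C@H]4C2=O | intermediate
18 | tricyclic 2,9-diketone: 3β-H, 4α-OAc, 16-OAc, 7α-OH, 8β-OPMB, 14α-OH | C[C@]12[C@@H](O)[C@H]3OC(C)(C)O[C@H]3[C@@H](CSc3ccccc3)[C@@H]1C(=O)[C@@]4(OCc3ccc(OC)cc3)[C@@H](O)C=C(COC(C)=O)[C@@H](OC(C)=O)[C@H]4C2=O | intermediate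
19 | 2β,7α,9β,14α-tetraol | C[C@]12[C@@H](O)[C@H]3OC(C)(C)O[C@H]3[C@@H](CSc3ccccc3)[C@@H]1[C@H](O)[C@@]4(OCc3ccc(OC)cc3)[C@@H](O)C=C(COC(C)=O)[C@@H](OC(C)=O)[C@H]4[C@@H]2O | intermediate
20 | 2,7,14-tris(triethylsilyl) ether with free 9β-OH | C[C@]12[C@@H](O[Si](CC)(CC)CC)[C@H]3OC(C)(C)O[C@H]3[C@@H](CSc3ccccc3)[C@@H]1[C@H](O)[C@@]4(OCc3ccc(OC)cc3)[C@@H](O[Si](CC)(CC)CC)C=C(COC(C)=O)[C@@H](OC(C)=O)[C@H]4[C@@H]2O[Si](CC)(CC)CC | intermediate
21 | 9-O-TBS-2,7,14-tri-O-TES ether | C[C@]12[C@@H](O[Si](CC)(CC)CC)[C@H]3OC(C)(C)O[C@H]3[C@@H](CSc3ccccc3)[C@@H]1[C@H](O[Si](C)(C)C(C)(C)C)[C@@]4(OCc3ccc(OC)cc3)[C@@H](O[Si](CC)(CC)CC)C=C(COC(C)=O)[C@@H](OC(C)=O)[C@H]4[C@@H]2O[Si](CC)(CC)CC | intermediate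
22 | C20 phenyl sulfoxide of 21 | C[C@]12[C@@H](O[Si](CC)(CC)CC)[C@H]3OC(C)(C)O[C@H]3[C@@H](CS(=O)c3ccccc3)[C@@H]1[C@H](O[Si](C)(C)C(C)(C)C)[C@@]4(OCc3ccc(OC)cc3)[C@@H](O[Si](CC)(CC)CC)C=C(COC(C)=O)[C@@H](OC(C)=O)[C@H]4[C@@H]2O[Si](CC)(CC)CC | intermediate
23 | 11(20)-exocyclic alkene | C[C@]12[C@@H](O[Si](CC)(CC)CC)[C@H]3OC(C)(C)O[C@H]3C(=C)[C@@H]1[C@H](O[Si](C)(C)C(C)(C)C)[C@@]4(OCc3ccc(OC)cc3)[C@@H](O[Si](CC)(CC)CC)C=C(COC(C)=O)[C@@H](OC(C)=O)[C@H]4[C@@H]2O[Si](CC)(CC)CC | intermediate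
24 | tertiary C8 alcohol (8β-OH, PMB removed) | C[C@]12[C@@H](O[Si](CC)(CC)CC)[C@H]3OC(C)(C)O[C@H]3C(=C)[C@@H]1[C@H](O[Si](C)(C)C(C)(C)C)[C@@]4(O)[C@@H](O[Si](CC)(CC)CC)C=C(COC(C)=O)[C@@H](OC(C)=O)[C@H]4[C@@H]2O[Si](CC)(CC)CC | intermediate
25 | 4α,8β,16-triol | C[C@]12[C@@H](O[Si](CC)(CC)CC)[C@H]3OC(C)(C)O[C@H]3C(=C)[C@@H]1[C@H](O[Si](C)(C)C(C)(C)C)[C@@]4(O)[C@@H](O[Si](CC)(CC)CC)C=C(CO)[C@@H](O)[C@H]4[C@@H]2O[Si](CC)(CC)CC | intermediate
26 | 16-acetate with free 4α-OH and 8β-OH | C[C@]12[C@@H](O[Si](CC)(CC)CC)[C@H]3OC(C)(C)O[C@H]3C(=C)[C@@H]1[C@H](O[Si](C)(C)C(C)(C)C)[C@@]4(O)[C@@H](O[Si](CC)(CC)CC)C=C(COC(C)=O)[C@@H](O)[C@H]4[C@@H]2O[Si](CC)(CC)CC | intermediate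
27 | 4α-mesylate of 26 | C[C@]12[C@@H](O[Si](CC)(CC)CC)[C@H]3OC(C)(C)O[C@H]3C(=C)[C@@H]1[C@H](O[Si](C)(C)C(C)(C)C)[C@@]4(O)[C@@H](O[Si](CC)(CC)CC)C=C(COC(C)=O)[C@@H](OS(C)(=O)=O)[C@H]4[C@@H]2O[Si](CC)(CC)CC | intermediate
28 | ten-membered ring C8 ketone: (3Z)-C3=C4, C5=C6 with C4 and C7 cis, 7-OTES, 9-OTBS, 2,14-di-OTES, 16-OAc, 12,13-acetonide | CC(=O)OCC1=C/[C@H](O[Si](CC)(CC)CC)C(=O)[C@@H](O[Si](C)(C)C(C)(C)C)[C@H]2C(=C)[C@@H]3OC(C)(C)O[C@@H]3[C@H](O[Si](CC)(CC)CC)[C@]2(C)[C@@H](O[Si](CC)(CC)CC)/C=C\1 | intermediate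
29 | 7-hydroxy-8-ketone | CC(=O)OCC1=C/[C@H](O)C(=O)[C@@H](O[Si](C)(C)C(C)(C)C)[C@H]2C(=C)[C@@H]3OC(C)(C)O[C@@H]3[C@H](O[Si](CC)(CC)CC)[C@]2(C)[C@@H](O[Si](CC)(CC)CC)/C=C\1 | intermediate
30 | 2-bromopropanoyl bromide (racemic) | CC(Br)C(Br)=O | starting material
31 | 7-O-(2-bromopropanoyl) ester | CC(=O)OCC1=C/[C@H](OC(=O)C(C)Br)C(=O)[C@@H](O[Si](C)(C)C(C)(C)C)[C@H]2C(=C)[C@@H]3OC(C)(C)O[C@@H]3[C@H](O[Si](CC)(CC)CC)[C@]2(C)[C@@H](O[Si](CC)(CC)CC)/C=C\1 | intermediate
32 | 8α-hydroxy-7,8-γ-lactone (17-Me cis to 8-OH), silyl ethers at C2, C9, C14 | CC(=O)OCC1=C/[C@@H]2OC(=O)[C@H](C)[C@@]2(O)[C@@H](O[Si](C)(C)C(C)(C)C)[C@H]2C(=C)[C@@H]3OC(C)(C)O[C@@H]3[C@H](O[Si](CC)(CC)CC)[C@]2(C)[C@@H](O[Si](CC)(CC)CC)/C=C\1 | intermediate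
33 | 2,9,14-triol | CC(=O)OCC1=C/[C@@H]2OC(=O)[C@H](C)[C@@]2(O)[C@@H](O)[C@H]2C(=C)[C@@H]3OC(C)(C)O[C@@H]3[C@H](O)[C@]2(C)[C@@H](O)/C=C\1 | intermediate
34 | 2,9,14,16-tetraacetate 12,13-acetonide | CC(=O)OCC1=C/[C@@H]2OC(=O)[C@H](C)[C@@]2(O)[C@@H](OC(C)=O)[C@H]2C(=C)[C@@H]3OC(C)(C)O[C@@H]3[C@H](OC(C)=O)[C@]2(C)[C@@H](OC(C)=O)/C=C\1 | intermediate
35 | 12α,13α-diol | CC(=O)OCC1=C/[C@@H]2OC(=O)[C@H](C)[C@@]2(O)[C@@H](OC(C)=O)[C@H]2C(=C)[C@H](O)[C@H](O)[C@H](OC(C)=O)[C@]2(C)[C@@H](OC(C)=O)/C=C\1 | intermediate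
36 | 11α,20-epoxy-12α,13α-diol | CC(=O)OCC1=C/[C@@H]2OC(=O)[C@H](C)[C@@]2(O)[C@@H](OC(C)=O)[C@H]2[C@@]3(CO3)[C@H](O)[C@H](O)[C@H](OC(C)=O)[C@]2(C)[C@@H](OC(C)=O)/C=C\1 | intermediate
37 | CNP0303383.2 | CC(=O)OCC1=C/[C@@H]2OC(=O)[C@H](C)[C@@]2(O)[C@@H](OC(C)=O)[C@H]2[C@@]3(CO3)[C@H](OC(=O)CC(C)C)[C@H](OC(=O)CC(C)C)[C@H](OC(C)=O)[C@]2(C)[C@@H](OC(C)=O)/C=C\1 | target

**Step count and risks**

Total steps: 26. Longest linear sequence: 23 (steps 1–3, then 7–26).

Most likely to fail: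

Step 10 (second Diels–Alder onto the donor-substituted enedione; reactivity, regiochemistry and face all matter). Fallback: a stepwise polar annulation instead of the cycloaddition, setting out from 16 and 10. MgBr2·OEt2 in CH2Cl2 at −78 °C chelates the C9 carbonyl and the C8 ether oxygen, so a vinylogous Mukaiyama–Michael addition of 10 through C4 to C3 gives the keto-aldehyde C9 silyl enol ether F1. A TMSOTf-catalysed intramolecular Mukaiyama aldol reaction of this enol ether onto the C7 aldehyde then closes ring C, and acidic work-up returns the route at 18.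

Step 18 (Grob fragmentation under alkoxide push). Fallback: a cationic, leaving-group-driven fragmentation, setting out from 26. Cl3CCN with catalytic DBU converts the C4 hydroxyl (the tertiary C8 hydroxyl does not react) into the C4 trichloroacetimidate F2. Catalytic TMSOTf in CH2Cl2 at −78 °C then ionises the imidate with participation of the antiperiplanar C3–C8 bond and the C8 hydroxyl as donor, giving the ketone and the (Z)-alkene and returning the route at 28.

Step 21 (intramolecular Reformatsky; the C8 configuration rests on a conformational argument). Fallback: an intermolecular, chelation-controlled Reformatsky addition, setting out from 29. Excess ethyl 2-bromopropanoate and Zn in THF form the zinc alkoxide of the C7 hydroxyl, which chelates the C8 carbonyl. The zinc enolate then adds from the C7–H side (Cram chelate, the same C8 configuration) to give the open-chain hydroxy ester adduct F3. This lactonises onto the C7 oxygen (spontaneously or with PPTS) and returns the route at 32.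

**Further compounds**

F1 | step 10 | Michael adduct: C9 trimethylsilyl enol ether of ring B carrying at C3 the (Z)-enal chain C4(OAc)–C5(CH2OAc)=C6–C7HO | C[C@]12[C@@H](O)[C@H]3OC(C)(C)O[C@H]3[C@@H](CSc3ccccc3)[C@@H]1C(O[Si](C)(C)C)=C(OCc3ccc(OC)cc3)[C@@H]([C@H](OC(C)=O)/C(COC(C)=O)=C\C=O)C2=O
F2 | step 18 | C4 O-trichloroacetimidate of 26 | C[C@]12[C@@H](O[Si](CC)(CC)CC)[C@H]3OC(C)(C)O[C@H]3C(=C)[C@@H]1[C@H](O[Si](C)(C)C(C)(C)C)[C@@]4(O)[C@@H](O[Si](CC)(CC)CC)C=C(COC(C)=O)[C@@H](OC(=N)C(Cl)(Cl)Cl)[C@H]4[C@@H]2O[Si](CC)(CC)CC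
F3 | step 21 | open-chain Reformatsky adduct of 29: ethyl ester at C19 with free 7-OH and 8-OH | CC(=O)OCC1=C/[C@H](O)[C@@](O)([C@@H](C)C(=O)OCC)[C@@H](O[Si](C)(C)C(C)(C)C)[C@H]2C(=C)[C@@H]3OC(C)(C)O[C@@H]3[C@H](O[Si](CC)(CC)CC)[C@]2(C)[C@@H](O[Si](CC)(CC)CC)/C=C\1
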